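## Retrosynthetic overview
1. The target comes from MOM removal and a late C7–H borylation/oxidation of a (3S)-5-methoxyisoflavanone core.
2. The C3–aryl bond and the C3 stereocentre come from a stereospecific 1,2-aryl shift (C4 to C3, semipinacol) in a cis-4-arylchromane-3,4-diol 3-triflate.
3. The cis-diol comes from 1,2-addition of the ring B chromenyllithium to (R)-3-hydroxy-5-methoxychroman-4-one.
4. The hydroxychromanone comes from resorcinol (as its ortho-lithiated dimethyl ether) and methyl (R)-glycidate. The bromochromene comes from catechol and 3-chloro-3-methylbut-1-yne.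
5. Ring order: ring C is closed on ring A, the pyran ring is closed on ring B, and the two halves are then joined. Both benzene rings are bought.

Assumption: the SMILES is read as the (3S) enantiomer, and methyl (R)-glycidate is bought enantiopure.

## Route

Step 1
Reactants: 1 resorcinol
Product: 2 1,3-dimethoxybenzene
Conditions: MeI (2.5 equiv), K2CO3, acetone, reflux
Reagents that add atoms: iodomethane, CI
Why: Williamson ether synthesis methylates both phenoxides by SN2, and one of the two equivalent methyl groups later serves as the temporary cap of the oxygen that becomes O1.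

Step 2
Reactants: 2 1,3-dimethoxybenzene; 3 methyl (R)-oxirane-2-carboxylate (methyl (R)-glycidate)
Product: 5 (R)-(2,6-dimethoxyphenyl)(oxiran-2-yl)methanone, via 2,6-dimethoxyphenyllithium 4 (not isolated)
Conditions: n-BuLi, THF, 0 °C to rt; cannulated into 3 (1.5 equiv), THF, −78 °C; H2O at −78 °C
Reagents that add atoms: n-butyllithium, [Li]CCCC (lithium held only by 4)
Why: Directed ortho-metalation between the two methoxy groups is followed by acyl substitution on the ester at −78 °C, where the hindered tetrahedral adduct lasts until the quench so that over-addition and epoxide opening stay slow, and the stereocentre of 3 is carried over untouched (chiral pool).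

Step 3
Reactants: 5 (R)-(2,6-dimethoxyphenyl)(oxiran-2-yl)methanone
Product: 7 (R)-3-hydroxy-5-methoxychroman-4-one, via chlorohydrin phenol 6 (not isolated)
Conditions: BCl3 (2.5 equiv), CH2Cl2, −78 to 0 °C; H2O; then K2CO3, acetone, 0 °C to rt
Reagents that add atoms: boron trichloride, ClB(Cl)Cl (chlorine held only by 6)
Why: Chelation-controlled mono-demethylation of the 2,6-dimethoxyaryl ketone runs alongside SN2 opening of the epoxide by chloride at the CH2 end, and the freed phenoxide then closes ring C by a 6-exo-tet Williamson displacement, so the C–O bond at the stereocentre is never broken and C3 stays (R).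

Step 4
Reactants: 8 catechol
Product: 9 2-(methoxymethoxy)phenol
Conditions: NaH (1.0 equiv), MOMCl (1.0 equiv), THF–DMF, 0 °C
Reagents that add atoms: chloromethyl methyl ether, COCCl
Why: Statistical mono-alkylation of a symmetrical diphenol (acetal protection) leaves one free phenol that steers the next two steps.

Step 5
Reactants: 9 2-(methoxymethoxy)phenol
Product: 10 4-bromo-2-(methoxymethoxy)phenol
Conditions: NBS, MeCN, −20 to 0 °C
Reagents that add atoms: N-bromosuccinimide, O=C1CCC(=O)N1Br
Why: Electrophilic aromatic bromination goes para to the free hydroxyl group, the strongest donor, as it does with guaiacol.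

Step 6
Reactants: 10 4-bromo-2-(methoxymethoxy)phenol; 11 3-chloro-3-methylbut-1-yne
Product: 12 4-bromo-2-(methoxymethoxy)-1-[(2-methylbut-3-yn-2-yl)oxy]benzene
Conditions: K2CO3, KI (cat.), CuI (cat.), DMF, 65 °C
Reagents that add atoms: none
Why: Copper-assisted Williamson-type O-propargylation of the only free phenol by the tertiary propargylic chloride is the standard entry to dimethylchromenes.

Step 7
Reactants: 12 4-bromo-2-(methoxymethoxy)-1-[(2-methylbut-3-yn-2-yl)oxy]benzene
Product: 13 6-bromo-8-(methoxymethoxy)-2,2-dimethyl-2H-chromene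
Conditions: o-xylene, 140 °C
Reagents that add atoms: none
Why: An aromatic propargyl Claisen rearrangement to the only free ortho position, a 1,5-hydrogen shift and an oxa-6π electrocyclisation form the pyran ring in one thermal cascade.

Step 8
Reactants: 13 6-bromo-8-(methoxymethoxy)-2,2-dimethyl-2H-chromene; 7 (R)-3-hydroxy-5-methoxychroman-4-one
Product: 16 (3R,4S)-5-methoxy-4-[8-(methoxymethoxy)-2,2-dimethyl-2H-chromen-6-yl]chromane-3,4-diol (cis-diol), via chromenyllithium 14 (not isolated), via chloromagnesium alkoxide 15 (not isolated)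
Conditions: 13, n-BuLi, THF, −78 °C; 7, t-BuMgCl (1.0 equiv), THF, −78 °C; combine, −78 to −30 °C; pH 7 buffer
Reagents that add atoms: n-butyllithium, [Li]CCCC (lithium held only by 14); tert-butylmagnesium chloride, CC(C)(C)[Mg]Cl (MgCl held only by 15)
Why: After lithium–bromine exchange the aryllithium adds 1,2 to the ketone, whose neighbouring magnesium alkoxide suppresses enolisation and forms a five-membered chelate that is attacked from the side of the C3 hydrogen (Cram chelate control), so the aryl group enters trans to the C3 oxygen and C4 is set as (S).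

Step 9
Reactants: 16 (3R,4S)-cis-diol
Product: 18 (3S)-5-methoxy-3-[8-(methoxymethoxy)-2,2-dimethyl-2H-chromen-6-yl]chroman-4-one, via C3 triflate 17 (not isolated)
Conditions: Tf2O (1.1 equiv), 2,6-lutidine (3 equiv), CH2Cl2, −78 to −20 °C; pH 7 buffer
Reagents that add atoms: trifluoromethanesulfonic anhydride, O=S(=O)(OS(=O)(=O)C(F)(F)F)C(F)(F)F (triflyl group held only by 17)
Why: Proposed new method: only the less hindered secondary hydroxyl is triflated, and because the peri 5-methoxy group forces the C4 aryl group pseudo-axial and hence antiperiplanar to the pseudo-axial C3–OTf bond, the electron-rich para-alkoxyaryl group migrates from C4 to C3 through a phenonium-like transition state with clean inversion while the C4 hydroxyl collapses to the ketone, turning the (3R) C–O centre into the (3S) C–aryl centre; the closest known reaction type is the stereospecific semipinacol rearrangement of acyclic 2-sulfonyloxy tertiary alcohols, which has not been shown on 4-arylchromane-3,4-diols (neoflavonoid to isoflavonoid skeleton), where ring contraction by migration of C4a is the competing path.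

Step 10
Reactants: 18 (3S)-5-methoxy-3-[8-(methoxymethoxy)-2,2-dimethyl-2H-chromen-6-yl]chroman-4-one
Product: 20 (3S)-7-hydroxy-5-methoxy-3-[8-(methoxymethoxy)-2,2-dimethyl-2H-chromen-6-yl]chroman-4-one, via C7 pinacol boronate 19 (not isolated)
Conditions: [Ir(OMe)(cod)]2 (2 mol %), dtbpy, B2pin2, THF, 60 °C; then N,N-dimethyl-p-toluidine N-oxide, rt; pH 7 buffer
Reagents that add atoms: bis(pinacolato)diboron, CC1(C)OB(OC1(C)C)B1OC(C)(C)C(C)(C)O1 (Bpin held only by 19); N,N-dimethyl-p-toluidine N-oxide, Cc1ccc(cc1)[N+](C)(C)[O-] (oxygen of the new phenol)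
Why: Sterically controlled iridium-catalysed aromatic C–H borylation takes C7–H, the only aromatic C–H without an ortho substituent, and the base-free amine N-oxide oxidation of the boronate gives the phenol without touching the acidic C3–H.

Step 11
Reactants: 20 (3S)-7-hydroxy-5-methoxy-3-[8-(methoxymethoxy)-2,2-dimethyl-2H-chromen-6-yl]chroman-4-one
Product: 21 (3S)-7-hydroxy-3-(8-hydroxy-2,2-dimethyl-2H-chromen-6-yl)-5-methoxychroman-4-one (target)
Conditions: ZnBr2, n-PrSH (2 equiv), CH2Cl2, 0 °C, 10 min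
Reagents that add atoms: none
Why: Lewis acid–thiol cleavage of the phenolic MOM acetal is complete in minutes under non-basic conditions, so the chromene, the methyl ether and the labile C3 stereocentre survive.

## Compound list
1 | resorcinol | Oc1cccc(O)c1 | starting material
2 | 1,3-dimethoxybenzene | COc1cccc(OC)c1 | intermediate
3 | methyl (R)-oxirane-2-carboxylate | COC(=O)[C@H]1CO1 | starting material
4 | 2,6-dimethoxyphenyllithium | [Li]c1c(OC)cccc1OC | intermediate
5 | (R)-(2,6-dimethoxyphenyl)(oxiran-2-yl)methanone | COc1cccc(OC)c1C(=O)[C@H]1CO1 | intermediate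
6 | (S)-3-chloro-2-hydroxy-1-(2-hydroxy-6-methoxyphenyl)propan-1-one | COc1cccc(O)c1C(=O)[C@H](O)CCl | intermediate
7 | (R)-3-hydroxy-5-methoxychroman-4-one | COc1cccc2c1C(=O)[C@H](O)CO2 | intermediate
8 | catechol | Oc1ccccc1O | starting material
9 | 2-(methoxymethoxy)phenol | Oc1ccccc1OCOC | intermediate
10 | 4-bromo-2-(methoxymethoxy)phenol | Oc1ccc(Br)cc1OCOC | intermediate
11 | 3-chloro-3-methylbut-1-yne | C#CC(C)(C)Cl | starting material
12 | 4-bromo-2-(methoxymethoxy)-1-[(2-methylbut-3-yn-2-yl)oxy]benzene | C#CC(C)(C)Oc1ccc(Br)cc1OCOC | intermediate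
13 | 6-bromo-8-(methoxymethoxy)-2,2-dimethyl-2H-chromene | Brc1cc(OCOC)c2OC(C)(C)C=Cc2c1 | intermediate
14 | [8-(methoxymethoxy)-2,2-dimethyl-2H-chromen-6-yl]lithium | [Li]c1cc(OCOC)c2OC(C)(C)C=Cc2c1 | intermediate
15 | chloromagnesium (R)-5-methoxy-4-oxochroman-3-olate | COc1cccc2c1C(=O)[C@H](O[Mg]Cl)CO2 | intermediate
16 | (3R,4S)-5-methoxy-4-[8-(methoxymethoxy)-2,2-dimethyl-2H-chromen-6-yl]chromane-3,4-diol | COc1cccc2c1[C@@](O)(c1cc(OCOC)c3OC(C)(C)C=Cc3c1)[C@H](O)CO2 | intermediate
17 | (3R,4S)-4-hydroxy-5-methoxy-4-[8-(methoxymethoxy)-2,2-dimethyl-2H-chromen-6-yl]chroman-3-yl trifluoromethanesulfonate | COc1cccc2c1[C@@](O)(c1cc(OCOC)c3OC(C)(C)C=Cc3c1)[C@H](OS(=O)(=O)C(F)(F)F)CO2 | intermediate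
18 | (3S)-5-methoxy-3-[8-(methoxymethoxy)-2,2-dimethyl-2H-chromen-6-yl]chroman-4-one | COc1cccc2c1C(=O)[C@@H](c1cc(OCOC)c3OC(C)(C)C=Cc3c1)CO2 | intermediate
19 | (3S)-5-methoxy-3-[8-(methoxymethoxy)-2,2-dimethyl-2H-chromen-6-yl]-7-(4,4,5,5-tetramethyl-1,3,2-dioxaborolan-2-yl)chroman-4-one | COc1cc(B3OC(C)(C)C(C)(C)O3)cc2c1C(=O)[C@@H](c1cc(OCOC)c3OC(C)(C)C=Cc3c1)CO2 | intermediate
20 | (3S)-7-hydroxy-5-methoxy-3-[8-(methoxymethoxy)-2,2-dimethyl-2H-chromen-6-yl]chroman-4-one | COc1cc(O)cc2c1C(=O)[C@@H](c1cc(OCOC)c3OC(C)(C)C=Cc3c1)CO2 | intermediate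
21 | (3S)-7-hydroxy-3-(8-hydroxy-2,2-dimethyl-2H-chromen-6-yl)-5-methoxychroman-4-one | COc1cc(O)cc2c1C(=O)[C@@H](c1cc(O)c3c(c1)C=CC(C)(C)O3)CO2 | target

## Totals and risks
Total step count: 11. Longest linear sequence: 8 (steps 4 to 11, from catechol).

**Step 9 (the new 1,2-aryl shift).**
- It may fail by ring contraction (migration of C4a), by loss of TfOH towards a 4-arylchromenylium salt, or by ionisation at C4.
- The fallback uses only known chemistry. It sets out from 4 and 13 and comes back at 18.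
- Aryllithium 4 is acylated with 3-chloropropanoyl chloride to 3-chloro-1-(2,6-dimethoxyphenyl)propan-1-one F1.
- BCl3 gives 3-chloro-1-(2-hydroxy-6-methoxyphenyl)propan-1-one F2, and K2CO3 closes it to 5-methoxychroman-4-one F3.
- Palladium-catalysed ketone α-arylation of F3 with bromide 13 (Pd2(dba)3, P(t-Bu)3, NaOt-Bu, toluene) gives the racemic isoflavanone F4.
- Asymmetric transfer hydrogenation under dynamic kinetic resolution (RuCl[(S,S)-TsDPEN](p-cymene), HCO2H/Et3N) gives the cis-(3S,4S)-isoflavan-4-ol F5.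
- Dess–Martin oxidation of F5 returns 18 without loss of configuration.

**Step 2 (aryllithium on an epoxy ester).**
- It may fail by attack at the epoxide CH2, by deprotonation at the oxirane carbon, or by double addition.
- The fallback sets out from 4 and comes back at 7. It avoids the epoxide and closes ring C in another way.
- Aryllithium 4 is acylated with methyl (R)-2,2-dimethyl-1,3-dioxolane-4-carboxylate to (R)-(2,6-dimethoxyphenyl)(2,2-dimethyl-1,3-dioxolan-4-yl)methanone F6.
- BCl3 followed by water removes the acetonide and one methyl ether, giving (R)-2,3-dihydroxy-1-(2-hydroxy-6-methoxyphenyl)propan-1-one F7.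
- An intramolecular Mitsunobu etherification (PPh3, DIAD) of the primary alcohol with the phenol gives 7.

**Step 10 (late C–H borylation).**
- It may fail by borylation or hydroboration of the chromene C=C, by low conversion, or by erosion of the enantiomeric excess.
- The fallback sets out from 2 and comes back at 20. It puts the C7 oxygen in before any sensitive group exists.
- Arene 2 is borylated ([Ir(OMe)(cod)]2, dtbpy, B2pin2) to 2-(3,5-dimethoxyphenyl)-4,4,5,5-tetramethyl-1,3,2-dioxaborolane F8.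
- H2O2 gives 3,5-dimethoxyphenol F9, and TIPSCl with imidazole gives (3,5-dimethoxyphenoxy)triisopropylsilane F10.
- n-BuLi lithiates between the two methoxy groups to 2,6-dimethoxy-4-(triisopropylsilyloxy)phenyllithium F11, which is acylated with 3 to the silyloxy oxiranyl ketone F12.
- BCl3 gives the silyloxy chlorohydrin phenol F13, and K2CO3 gives (R)-3-hydroxy-5-methoxy-7-(triisopropylsilyloxy)chroman-4-one F14.
- t-BuMgCl gives the silyloxy chloromagnesium alkoxide F15, and 14 adds to it to give the silyloxy cis-diol F16.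
- Tf2O with 2,6-lutidine gives the silyloxy C3 triflate F17, which rearranges to the 7-silyloxy isoflavanone F18.
- Et3N·3HF then frees the phenol to give 20.

## Further compounds
F1 | step 9 | 3-chloro-1-(2,6-dimethoxyphenyl)propan-1-one | COc1cccc(OC)c1C(=O)CCCl
F2 | step 9 | 3-chloro-1-(2-hydroxy-6-methoxyphenyl)propan-1-one | COc1cccc(O)c1C(=O)CCCl
F3 | step 9 | 5-methoxychroman-4-one | COc1cccc2c1C(=O)CCO2
F4 | step 9 | racemic 5-methoxy-3-[8-(methoxymethoxy)-2,2-dimethyl-2H-chromen-6-yl]chroman-4-one | COc1cccc2c1C(=O)C(c1cc(OCOC)c3OC(C)(C)C=Cc3c1)CO2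
F5 | step 9 | (3S,4S)-5-methoxy-3-[8-(methoxymethoxy)-2,2-dimethyl-2H-chromen-6-yl]chroman-4-ol | COc1cccc2c1[C@@H](O)[C@@H](c1cc(OCOC)c3OC(C)(C)C=Cc3c1)CO2
F6 | step 2 | (R)-(2,6-dimethoxyphenyl)(2,2-dimethyl-1,3-dioxolan-4-yl)methanone | COc1cccc(OC)c1C(=O)[C@H]1COC(C)(C)O1
F7 | step 2 | (R)-2,3-dihydroxy-1-(2-hydroxy-6-methoxyphenyl)propan-1-one | COc1cccc(O)c1C(=O)[C@H](O)CO
F8 | step 10 | 2-(3,5-dimethoxyphenyl)-4,4,5,5-tetramethyl-1,3,2-dioxaborolane | COc1cc(OC)cc(c1)B1OC(C)(C)C(C)(C)O1
F9 | step 10 | 3,5-dimethoxyphenol | COc1cc(O)cc(OC)c1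
F10 | step 10 | (3,5-dimethoxyphenoxy)triisopropylsilane | COc1cc(OC)cc(O[Si](C(C)C)(C(C)C)C(C)C)c1
F11 | step 10 | 2,6-dimethoxy-4-(triisopropylsilyloxy)phenyllithium | [Li]c1c(OC)cc(O[Si](C(C)C)(C(C)C)C(C)C)cc1OC
F12 | step 10 | (R)-[2,6-dimethoxy-4-(triisopropylsilyloxy)phenyl](oxiran-2-yl)methanone | COc1cc(O[Si](C(C)C)(C(C)C)C(C)C)cc(OC)c1C(=O)[C@H]1CO1
F13 | step 10 | (S)-3-chloro-2-hydroxy-1-[2-hydroxy-6-methoxy-4-(triisopropylsilyloxy)phenyl]propan-1-one | COc1cc(O[Si](C(C)C)(C(C)C)C(C)C)cc(O)c1C(=O)[C@H](O)CCl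
F14 | step 10 | (R)-3-hydroxy-5-methoxy-7-(triisopropylsilyloxy)chroman-4-one | COc1cc(O[Si](C(C)C)(C(C)C)C(C)C)cc2c1C(=O)[C@H](O)CO2
F15 | step 10 | chloromagnesium (R)-5-methoxy-4-oxo-7-(triisopropylsilyloxy)chroman-3-olate | COc1cc(O[Si](C(C)C)(C(C)C)C(C)C)cc2c1C(=O)[C@H](O[Mg]Cl)CO2
F16 | step 10 | (3R,4S)-5-methoxy-4-[8-(methoxymethoxy)-2,2-dimethyl-2H-chromen-6-yl]-7-(triisopropylsilyloxy)chromane-3,4-diol | COc1cc(O[Si](C(C)C)(C(C)C)C(C)C)cc2c1[C@@](O)(c1cc(OCOC)c3OC(C)(C)C=Cc3c1)[C@H](O)CO2
F17 | step 10 | (3R,4S)-4-hydroxy-5-methoxy-4-[8-(methoxymethoxy)-2,2-dimethyl-2H-chromen-6-yl]-7-(triisopropylsilyloxy)chroman-3-yl trifluoromethanesulfonate | COc1cc(O[Si](C(C)C)(C(C)C)C(C)C)cc2c1[C@@](O)(c1cc(OCOC)c3OC(C)(C)C=Cc3c1)[C@H](OS(=O)(=O)C(F)(F)F)CO2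
F18 | step 10 | (3S)-5-methoxy-3-[8-(methoxymethoxy)-2,2-dimethyl-2H-chromen-6-yl]-7-(triisopropylsilyloxy)chroman-4-one | COc1cc(O[Si](C(C)C)(C(C)C)C(C)C)cc2c1C(=O)[C@@H](c1cc(OCOC)c3OC(C)(C)C=Cc3c1)CO2
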